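The route rests on cutting the cyclobutane bond C1–C4, the bond between the two ring carbons that carry the 2-aminoimidazole rings. Each of these carbons is attached to imidazole C4, a carbon that can be carried as an ester carbonyl, so C1 and C4 are latent enolate carbons. The trans pair C2/C3 with its amidomethyl arms is bought as a C2-symmetric cyclohexene diacid. Oxidation of a diester bis-enolate closes the four-membered ring and sets C1 and C4 in one operation. Its precursor is the (3S,4S)-3,4-bis(silyloxymethyl)adipate, used here as the di-tert-butyl ester with triisopropylsilyl ethers.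

Key step: step 5

Remarks on the chemistry (assumptions):
- Diacid 1, (1S,2S), has the sense of chirality needed at C2 and C3 of the target; from 7 to 22 the ring carbons bearing the carbonyl-derived groups are S and those bearing the aminomethyl arms are R.
- tert-Butyl esters are used at the enolate stage because a methyl adipate mono-enolate can close to a cyclopentanone (Dieckmann) before the second deprotonation; TIPS ethers are used because they withstand the periodate medium and prefer the anti arrangement that the ring closure needs.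
- The pyrrole amides are installed before the imidazoles, and the chloromethyl ketones are made through diazoketones, because an electrophilic halogenation of a methyl ketone would also halogenate the unbrominated pyrrole.
- The acyl donors 12 and 14 are assumed to be purchased; 22 is liberated as the free base.

Step 1
Reactants: 1 (1S,2S)-cyclohex-4-ene-1,2-dicarboxylic acid
Product: 2 [(1S,2S)-cyclohex-4-ene-1,2-diyl]dimethanol
Conditions: LiAlH4 (3 equiv), THF, 0 °C to reflux; then H2O quench
Reagents that add atoms: none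
Why: Hydride reduction of carboxylic acids to primary alcohols with LiAlH4; the carboxylate salts are not enolised, so the trans (S,S) pair is carried over unchanged.

Step 2
Reactants: 2 [(1S,2S)-cyclohex-4-ene-1,2-diyl]dimethanol
Product: 3 (4S,5S)-4,5-bis[(triisopropylsilyloxy)methyl]cyclohex-1-ene
Conditions: iPr3SiCl (2.4 equiv), imidazole (5 equiv), DMF, 25 °C
Reagents that add atoms: chlorotriisopropylsilane, CC(C)[Si](Cl)(C(C)C)C(C)C
Why: Imidazole-promoted silyl ether formation on two unhindered primary alcohols; TIPS ethers should survive the acidic oxidation, the strong base and the ester formation that follow.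

Step 3
Reactants: 3 (4S,5S)-4,5-bis[(triisopropylsilyloxy)methyl]cyclohex-1-ene
Product: 4 (3S,4S)-3,4-bis[(triisopropylsilyloxy)methyl]hexanedioic acid
Conditions: RuCl3·xH2O (2 mol%), NaIO4 (4.5 equiv), EtOAc/MeCN/H2O, 0 to 25 °C
Reagents that add atoms: NaIO4, [Na+].[O-]I(=O)(=O)=O; water, O
Why: RuO4-catalysed oxidative cleavage of a cis-disubstituted ring alkene to the dicarboxylic acid; both stereocentres are beta to the new carboxyl groups and cannot epimerise, and trialkylsilyl ethers without aryl groups tolerate the oxidant.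

Step 4
Reactants: 4 (3S,4S)-3,4-bis[(triisopropylsilyloxy)methyl]hexanedioic acid
Product: 5 di-tert-butyl (3S,4S)-3,4-bis[(triisopropylsilyloxy)methyl]hexanedioate
Conditions: tert-butyl 2,2,2-trichloroacetimidate (4 equiv), CH2Cl2/cyclohexane, 25 °C
Reagents that add atoms: tert-butyl 2,2,2-trichloroacetimidate, CC(C)(C)OC(=N)C(Cl)(Cl)Cl
Why: Imidate esterification, in which the carboxylic acid itself protonates the trichloroacetimidate and captures the tert-butyl cation; no external acid is needed, so the silyl ethers should stay in place.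

Step 5
Reactants: 5 di-tert-butyl (3S,4S)-3,4-bis[(triisopropylsilyloxy)methyl]hexanedioate
Product: 7 di-tert-butyl (1S,2S,3R,4R)-3,4-bis[(triisopropylsilyloxy)methyl]cyclobutane-1,2-dicarboxylate, via dilithium bis-enolate 6 (not isolated)
Conditions: LiN(iPr)2 (2.3 equiv, commercial solution), THF, −78 °C, 5 added over 1 h; the enolate solution cannulated into CuBr2 (2.5 equiv) in THF, −78 to 0 °C, 0.01 M; then KOtBu (0.2 equiv), t-BuOH/THF, 25 °C
Reagents that add atoms: none
Why: Slow addition of 5 to excess amide base turns both ester termini into lithium enolates (6) before either can attack the other ester, which as a tert-butyl ester is in any case a poor Claisen acceptor; divalent copper then takes one electron from an enolate to give an alpha-ester radical that attacks the alpha-carbon of the second enolate, and a second CuBr2 oxidises the resulting radical anion, so the ring bond C1–C2 of 7 (C1–C4 of the target) forms while two CuBr2 go to monovalent copper (if bromine is transferred instead, the remaining enolate displaces the alpha-bromide and the same bond results). The closest known reaction type is the oxidative coupling of ester enolates with CuBr2 or I2 in its intramolecular form, which turns diester bis-enolates into cycloalkane-1,2-dicarboxylates. The cyclobutane closes in a 4-exo-trig mode on the radical path (4-exo-tet on the halide path), the C=C of the accepting enolate lying outside the new ring. The two new stereocentres, C1 and C2 of 7, are controlled by the resident centres C3 and C4, each ester taking the face of its enolate carbon away from the adjacent silyloxymethyl group; as all-trans is also the thermodynamic arrangement, the closing KOtBu treatment would move any cis ester to the same isomer through its enolate. The step needs ring closure to beat intermolecular coupling: the bulky silyloxymethyl groups prefer to lie anti, which places the two enolate arms gauche and within bonding distance, and the high dilution at the oxidation stage disfavours oligomers.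

Step 6
Reactants: 7 di-tert-butyl (1S,2S,3R,4R)-3,4-bis[(triisopropylsilyloxy)methyl]cyclobutane-1,2-dicarboxylate
Product: 8 di-tert-butyl (1S,2S,3R,4R)-3,4-bis(hydroxymethyl)cyclobutane-1,2-dicarboxylate
Conditions: Bu4NF (2.5 equiv), THF, 0 to 25 °C
Reagents that add atoms: none
Why: Fluoride-induced desilylation of primary silyl ethers; the hindered tert-butyl esters should resist attack by the liberated alkoxides, so no lactone is expected.

Step 7
Reactants: 8 di-tert-butyl (1S,2S,3R,4R)-3,4-bis(hydroxymethyl)cyclobutane-1,2-dicarboxylate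
Product: 9 di-tert-butyl (1S,2S,3R,4R)-3,4-bis[(methanesulfonyloxy)methyl]cyclobutane-1,2-dicarboxylate
Conditions: MsCl (2.4 equiv), Et3N (3 equiv), CH2Cl2, 0 °C
Reagents that add atoms: methanesulfonyl chloride, CS(=O)(=O)Cl
Why: Sulfonylation of primary alcohols; cyclisation of a monomesylate to a tetrahydrofuran is blocked because that ring would be trans-fused to the cyclobutane.

Step 8
Reactants: 9 di-tert-butyl (1S,2S,3R,4R)-3,4-bis[(methanesulfonyloxy)methyl]cyclobutane-1,2-dicarboxylate
Product: 10 di-tert-butyl (1S,2S,3R,4R)-3,4-bis(azidomethyl)cyclobutane-1,2-dicarboxylate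
Conditions: NaN3 (4 equiv), DMF, 65 °C
Reagents that add atoms: NaN3, [Na+].[N-]=[N+]=[N-]
Why: SN2 displacement of primary mesylates by azide in a dipolar aprotic solvent; the reacting carbons are not stereocentres and the medium is too weakly basic to disturb the ester alpha-carbons.

Step 9
Reactants: 10 di-tert-butyl (1S,2S,3R,4R)-3,4-bis(azidomethyl)cyclobutane-1,2-dicarboxylate
Product: 11 di-tert-butyl (1S,2S,3R,4R)-3,4-bis(aminomethyl)cyclobutane-1,2-dicarboxylate
Conditions: H2 (1 atm), 10% Pd/C, MeOH, 25 °C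
Reagents that add atoms: none
Why: Catalytic hydrogenation of alkyl azides to primary amines, done before any aryl bromide is present; the tert-butyl esters are too hindered to be attacked by the new amines.

Step 10
Reactants: 11 di-tert-butyl (1S,2S,3R,4R)-3,4-bis(aminomethyl)cyclobutane-1,2-dicarboxylate; 12 2,2,2-trichloro-1-(1H-pyrrol-2-yl)ethan-1-one
Product: 13 all-trans di-tert-butyl 3-(aminomethyl)-4-[(1H-pyrrole-2-carboxamido)methyl]cyclobutane-1,2-dicarboxylate (configuration as in 7)
Conditions: 11 (2 equiv), 12 (1 equiv) added over 6 h, MeCN, 0 to 25 °C, 0.02 M; unreacted 11 recovered by acid–base extraction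
Reagents that add atoms: none
Why: Haloform-type N-acylation of a primary amine by a trichloromethyl ketone with loss of chloroform; the two amines are exchanged by the C2 axis, so monoacylation gives one compound, and excess diamine, slow addition and dilution should hold back the second acylation.

Step 11
Reactants: 13 all-trans di-tert-butyl 3-(aminomethyl)-4-[(1H-pyrrole-2-carboxamido)methyl]cyclobutane-1,2-dicarboxylate; 14 1-(4-bromo-1H-pyrrol-2-yl)-2,2,2-trichloroethan-1-one
Product: 15 all-trans di-tert-butyl 3-[(4-bromo-1H-pyrrole-2-carboxamido)methyl]-4-[(1H-pyrrole-2-carboxamido)methyl]cyclobutane-1,2-dicarboxylate (configuration as in 7)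
Conditions: 14 (1.1 equiv), Et3N (0.2 equiv), MeCN, 25 °C
Reagents that add atoms: none
Why: The same haloform-type acylation on the one remaining primary amine; the pyrrole and amide N–H groups are not nucleophilic enough to compete.

Step 12
Reactants: 15 all-trans di-tert-butyl 3-[(4-bromo-1H-pyrrole-2-carboxamido)methyl]-4-[(1H-pyrrole-2-carboxamido)methyl]cyclobutane-1,2-dicarboxylate
Product: 16 all-trans 3-[(4-bromo-1H-pyrrole-2-carboxamido)methyl]-4-[(1H-pyrrole-2-carboxamido)methyl]cyclobutane-1,2-dicarboxylic acid (configuration as in 7)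
Conditions: CF3CO2H/CH2Cl2 (1:1), 0 to 25 °C
Reagents that add atoms: none
Why: Acidolysis of tert-butyl esters with loss of isobutene (E1); secondary amides and 2-acylpyrroles are stable to this acid and no stereocentre is touched.

Step 13
Reactants: 16 all-trans 3-[(4-bromo-1H-pyrrole-2-carboxamido)methyl]-4-[(1H-pyrrole-2-carboxamido)methyl]cyclobutane-1,2-dicarboxylic acid
Product: 19 all-trans 1,2-bis(chloroacetyl)-3-[(4-bromo-1H-pyrrole-2-carboxamido)methyl]-4-[(1H-pyrrole-2-carboxamido)methyl]cyclobutane (configuration as in 7), via bis(isobutyl carbonic) mixed anhydride 17 (not isolated), via bis(diazomethyl ketone) 18 (not isolated)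
Conditions: iBuOCOCl (2.3 equiv), N-methylmorpholine (2.3 equiv), THF, −15 °C; CH2N2 (excess) in Et2O, −15 to 0 °C; then HCl (4 M in dioxane), 0 °C
Reagents that add atoms: diazomethane, C=[N+]=[N-]; hydrogen chloride, Cl
Why: Mixed-anhydride activation, C-acylation of diazomethane (the first stage of the Arndt–Eistert sequence) and hydrochlorination of the diazoketone should give the chloromethyl ketones without any electrophilic halogen source, so the unbrominated pyrrole is not at risk.

Step 14
Reactants: 19 all-trans 1,2-bis(chloroacetyl)-3-[(4-bromo-1H-pyrrole-2-carboxamido)methyl]-4-[(1H-pyrrole-2-carboxamido)methyl]cyclobutane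
Product: 21 all-trans 1,2-bis(aminoacetyl)-3-[(4-bromo-1H-pyrrole-2-carboxamido)methyl]-4-[(1H-pyrrole-2-carboxamido)methyl]cyclobutane dihydrochloride (configuration as in 7), via bis(diformylamide) 20 (not isolated)
Conditions: NaN(CHO)2 (2.5 equiv), MeCN, 40 °C; then HCl, MeOH, 25 °C
Reagents that add atoms: NaN(CHO)2, [Na+].O=C[N-]C=O; hydrogen chloride, Cl
Why: Gabriel-type SN2 amination of an alpha-chloroketone with diformylamide, then acidic methanolysis of the formyl groups; the amine is kept as its hydrochloride so that it cannot self-condense to a dihydropyrazine.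

Step 15
Reactants: 21 all-trans 1,2-bis(aminoacetyl)-3-[(4-bromo-1H-pyrrole-2-carboxamido)methyl]-4-[(1H-pyrrole-2-carboxamido)methyl]cyclobutane dihydrochloride
Product: 22 desbromosceptrin, the all-trans cyclobutane with 2-amino-1H-imidazol-4(5)-yl groups on C1 and C4 (both S), a (pyrrole-2-carboxamido)methyl group on C2 (R) and a (4-bromopyrrole-2-carboxamido)methyl group on C3 (R)
Conditions: H2NCN (10 equiv), H2O, pH 4.5, 95 °C; then aqueous NaOH to pH 10, reversed-phase chromatography
Reagents that add atoms: cyanamide, NC#N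
Why: Marckwald-type condensation of an alpha-aminoketone with cyanamide: the amine adds to the nitrile to give a guanidine, which closes onto the ketone and dehydrates to the aromatic 2-aminoimidazole; C1 and C4 should stay trans because all-trans is the thermodynamic arrangement.

Compound list
1 | (1S,2S)-cyclohex-4-ene-1,2-dicarboxylic acid | C1[C@H](C(=O)O)[C@@H](C(=O)O)CC=C1 | starting material
2 | [(1S,2S)-cyclohex-4-ene-1,2-diyl]dimethanol | C1[C@H](CO)[C@@H](CO)CC=C1 | intermediate
3 | (4S,5S)-4,5-bis[(triisopropylsilyloxy)methyl]cyclohex-1-ene | C1[C@H](CO[Si](C(C)C)(C(C)C)C(C)C)[C@@H](CO[Si](C(C)C)(C(C)C)C(C)C)CC=C1 | intermediate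
4 | (3S,4S)-3,4-bis[(triisopropylsilyloxy)methyl]hexanedioic acid | OC(=O)C[C@H](CO[Si](C(C)C)(C(C)C)C(C)C)[C@@H](CO[Si](C(C)C)(C(C)C)C(C)C)CC(=O)O | intermediate
5 | di-tert-butyl (3S,4S)-3,4-bis[(triisopropylsilyloxy)methyl]hexanedioate | CC(C)(C)OC(=O)C[C@H](CO[Si](C(C)C)(C(C)C)C(C)C)[C@@H](CO[Si](C(C)C)(C(C)C)C(C)C)CC(=O)OC(C)(C)C | intermediate
6 | dilithium bis-enolate of 5 (formed in the flask) | CC(C)(C)OC(O[Li])=C[C@H](CO[Si](C(C)C)(C(C)C)C(C)C)[C@@H](CO[Si](C(C)C)(C(C)C)C(C)C)C=C(O[Li])OC(C)(C)C | intermediate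
7 | di-tert-butyl (1S,2S,3R,4R)-3,4-bis[(triisopropylsilyloxy)methyl]cyclobutane-1,2-dicarboxylate (all-trans) | CC(C)(C)OC(=O)[C@H]1[C@H](CO[Si](C(C)C)(C(C)C)C(C)C)[C@@H](CO[Si](C(C)C)(C(C)C)C(C)C)[C@@H]1C(=O)OC(C)(C)C | intermediate
8 | di-tert-butyl (1S,2S,3R,4R)-3,4-bis(hydroxymethyl)cyclobutane-1,2-dicarboxylate | CC(C)(C)OC(=O)[C@H]1[C@H](CO)[C@@H](CO)[C@@H]1C(=O)OC(C)(C)C | intermediate
9 | di-tert-butyl (1S,2S,3R,4R)-3,4-bis[(methanesulfonyloxy)methyl]cyclobutane-1,2-dicarboxylate | CC(C)(C)OC(=O)[C@H]1[C@H](COS(C)(=O)=O)[C@@H](COS(C)(=O)=O)[C@@H]1C(=O)OC(C)(C)C | intermediate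
10 | di-tert-butyl (1S,2S,3R,4R)-3,4-bis(azidomethyl)cyclobutane-1,2-dicarboxylate | CC(C)(C)OC(=O)[C@H]1[C@H](CN=[N+]=[N-])[C@@H](CN=[N+]=[N-])[C@@H]1C(=O)OC(C)(C)C | intermediate
11 | di-tert-butyl (1S,2S,3R,4R)-3,4-bis(aminomethyl)cyclobutane-1,2-dicarboxylate | CC(C)(C)OC(=O)[C@H]1[C@H](CN)[C@@H](CN)[C@@H]1C(=O)OC(C)(C)C | intermediate
12 | 2,2,2-trichloro-1-(1H-pyrrol-2-yl)ethan-1-one | O=C(c1ccc[nH]1)C(Cl)(Cl)Cl | starting material
13 | all-trans di-tert-butyl 3-(aminomethyl)-4-[(1H-pyrrole-2-carboxamido)methyl]cyclobutane-1,2-dicarboxylate | CC(C)(C)OC(=O)[C@H]1[C@H](CNC(=O)c2ccc[nH]2)[C@@H](CN)[C@@H]1C(=O)OC(C)(C)C | intermediate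
14 | 1-(4-bromo-1H-pyrrol-2-yl)-2,2,2-trichloroethan-1-one | O=C(c1cc(Br)c[nH]1)C(Cl)(Cl)Cl | starting material
15 | all-trans di-tert-butyl 3-[(4-bromo-1H-pyrrole-2-carboxamido)methyl]-4-[(1H-pyrrole-2-carboxamido)methyl]cyclobutane-1,2-dicarboxylate | CC(C)(C)OC(=O)[C@H]1[C@H](CNC(=O)c2ccc[nH]2)[C@@H](CNC(=O)c2cc(Br)c[nH]2)[C@@H]1C(=O)OC(C)(C)C | intermediate
16 | all-trans 3-[(4-bromo-1H-pyrrole-2-carboxamido)methyl]-4-[(1H-pyrrole-2-carboxamido)methyl]cyclobutane-1,2-dicarboxylic acid | OC(=O)[C@H]1[C@H](CNC(=O)c2ccc[nH]2)[C@@H](CNC(=O)c2cc(Br)c[nH]2)[C@@H]1C(=O)O | intermediate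
17 | bis(isobutyl carbonic) mixed anhydride of 16 (formed in the flask) | CC(C)COC(=O)OC(=O)[C@H]1[C@H](CNC(=O)c2ccc[nH]2)[C@@H](CNC(=O)c2cc(Br)c[nH]2)[C@@H]1C(=O)OC(=O)OCC(C)C | intermediate
18 | bis(diazomethyl ketone) derived from 16 (formed in the flask) | [N-]=[N+]=CC(=O)[C@H]1[C@H](CNC(=O)c2ccc[nH]2)[C@@H](CNC(=O)c2cc(Br)c[nH]2)[C@@H]1C(=O)C=[N+]=[N-] | intermediate
19 | all-trans 1,2-bis(chloroacetyl)-3-[(4-bromo-1H-pyrrole-2-carboxamido)methyl]-4-[(1H-pyrrole-2-carboxamido)methyl]cyclobutane | ClCC(=O)[C@H]1[C@H](CNC(=O)c2ccc[nH]2)[C@@H](CNC(=O)c2cc(Br)c[nH]2)[C@@H]1C(=O)CCl | intermediate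
20 | bis(N,N-diformylaminoacetyl) compound from 19 (formed in the flask) | O=CN(C=O)CC(=O)[C@H]1[C@H](CNC(=O)c2ccc[nH]2)[C@@H](CNC(=O)c2cc(Br)c[nH]2)[C@@H]1C(=O)CN(C=O)C=O | intermediate
21 | all-trans 1,2-bis(aminoacetyl)-3-[(4-bromo-1H-pyrrole-2-carboxamido)methyl]-4-[(1H-pyrrole-2-carboxamido)methyl]cyclobutane dihydrochloride | Cl.Cl.NCC(=O)[C@H]1[C@H](CNC(=O)c2ccc[nH]2)[C@@H](CNC(=O)c2cc(Br)c[nH]2)[C@@H]1C(=O)CN | intermediate
22 | desbromosceptrin | Nc1ncc([C@H]2[C@H](CNC(=O)c3ccc[nH]3)[C@@H](CNC(=O)c3cc(Br)c[nH]3)[C@@H]2c2cnc(N)[nH]2)[nH]1 | target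

Total step count: 15. Longest linear sequence: 15 steps (1 to 22); 12 and 14 are purchased.

Steps most likely to fail

1. Step 5. Ring closure may lose to intermolecular enolate coupling, or stop at alpha-bromination without closing the strained ring. The fallback sets out from 5 and comes back at 7, making the same bond by enolate alkylation. Compound 5 is treated with LiN(iPr)2 and Me3SiCl to give the bis(trimethylsilyl ketene acetal) F1. NBS in THF at −78 °C brominates both alpha-carbons to give the 2,5-dibromoadipate F2 as a mixture of bromide epimers. NaH in DMF enolises one alpha-bromo ester, which displaces the other bromide (4-exo-tet) and then loses HBr to give the cyclobut-1-ene-1,2-dicarboxylate F3. Hydrogenation over Pd/C should give the 1,2-cis diester F4 as one isomer, since the C2 axis makes the two alkene faces equivalent. KOtBu in t-BuOH then epimerises the ester that is cis to both neighbours and gives 7.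

2. Step 10. The second amine may be acylated as fast as the first, leaving diamine and bis-amide beside the wanted monoamide. The fallback sets out from 8 and comes back at 13, differentiating the two arms at the diol stage. Ag2O, TsCl and catalytic KI in CH2Cl2 should give the monotosylate F5 selectively. NaN3 in DMF gives the azido alcohol F6, and hydrogenation over Pd/C gives the amino alcohol F7. Acylation with 12 at nitrogen gives the hydroxy amide F8. MsCl and Et3N give the mesylate F9, NaN3 gives the azide F10, and hydrogenation over Pd/C gives 13.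

3. Step 13. Double activation may be incomplete, so that diazomethane methylates free carboxyl groups, or the diazoketone may decompose before hydrochlorination. The fallback sets out from 16 and comes back at 19 without diazomethane. 4-Nitrophenol and diisopropylcarbodiimide convert 16 into the bis(4-nitrophenyl ester) F11. Dimethylsulfoxonium methylide (from trimethylsulfoxonium iodide and KOtBu in THF, in excess to cover the N–H groups) acylates to the bis(beta-keto sulfoxonium ylide) F12. Anhydrous HCl in THF at 65 °C then displaces dimethyl sulfoxide and gives 19.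

Further compounds
F1 | step 5 | bis(trimethylsilyl ketene acetal) of 5 | CC(C)(C)OC(O[Si](C)(C)C)=C[C@H](CO[Si](C(C)C)(C(C)C)C(C)C)[C@@H](CO[Si](C(C)C)(C(C)C)C(C)C)C=C(O[Si](C)(C)C)OC(C)(C)C
F2 | step 5 | di-tert-butyl (3S,4S)-2,5-dibromo-3,4-bis[(triisopropylsilyloxy)methyl]hexanedioate (bromide epimers) | CC(C)(C)OC(=O)C(Br)[C@H](CO[Si](C(C)C)(C(C)C)C(C)C)[C@@H](CO[Si](C(C)C)(C(C)C)C(C)C)C(Br)C(=O)OC(C)(C)C
F3 | step 5 | di-tert-butyl (3R,4R)-3,4-bis[(triisopropylsilyloxy)methyl]cyclobut-1-ene-1,2-dicarboxylate | CC(C)(C)OC(=O)C1=C(C(=O)OC(C)(C)C)[C@H](CO[Si](C(C)C)(C(C)C)C(C)C)[C@H]1CO[Si](C(C)C)(C(C)C)C(C)C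
F4 | step 5 | di-tert-butyl (1S,2R,3R,4R)-3,4-bis[(triisopropylsilyloxy)methyl]cyclobutane-1,2-dicarboxylate (1,2-cis isomer) | CC(C)(C)OC(=O)[C@H]1[C@H](CO[Si](C(C)C)(C(C)C)C(C)C)[C@@H](CO[Si](C(C)C)(C(C)C)C(C)C)[C@H]1C(=O)OC(C)(C)C
F5 | step 10 | all-trans di-tert-butyl 3-(hydroxymethyl)-4-[(4-methylbenzenesulfonyloxy)methyl]cyclobutane-1,2-dicarboxylate | CC(C)(C)OC(=O)[C@H]1[C@H](COS(=O)(=O)c2ccc(C)cc2)[C@@H](CO)[C@@H]1C(=O)OC(C)(C)C
F6 | step 10 | all-trans di-tert-butyl 3-(azidomethyl)-4-(hydroxymethyl)cyclobutane-1,2-dicarboxylate | CC(C)(C)OC(=O)[C@H]1[C@H](CN=[N+]=[N-])[C@@H](CO)[C@@H]1C(=O)OC(C)(C)C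
F7 | step 10 | all-trans di-tert-butyl 3-(aminomethyl)-4-(hydroxymethyl)cyclobutane-1,2-dicarboxylate | CC(C)(C)OC(=O)[C@H]1[C@H](CN)[C@@H](CO)[C@@H]1C(=O)OC(C)(C)C
F8 | step 10 | all-trans di-tert-butyl 3-(hydroxymethyl)-4-[(1H-pyrrole-2-carboxamido)methyl]cyclobutane-1,2-dicarboxylate | CC(C)(C)OC(=O)[C@H]1[C@H](CNC(=O)c2ccc[nH]2)[C@@H](CO)[C@@H]1C(=O)OC(C)(C)C
F9 | step 10 | all-trans di-tert-butyl 3-[(methanesulfonyloxy)methyl]-4-[(1H-pyrrole-2-carboxamido)methyl]cyclobutane-1,2-dicarboxylate | CC(C)(C)OC(=O)[C@H]1[C@H](CNC(=O)c2ccc[nH]2)[C@@H](COS(C)(=O)=O)[C@@H]1C(=O)OC(C)(C)C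
F10 | step 10 | all-trans di-tert-butyl 3-(azidomethyl)-4-[(1H-pyrrole-2-carboxamido)methyl]cyclobutane-1,2-dicarboxylate | CC(C)(C)OC(=O)[C@H]1[C@H](CNC(=O)c2ccc[nH]2)[C@@H](CN=[N+]=[N-])[C@@H]1C(=O)OC(C)(C)C
F11 | step 13 | bis(4-nitrophenyl) ester of 16 | O=C(Oc1ccc(cc1)[N+](=O)[O-])[C@H]1[C@H](CNC(=O)c2ccc[nH]2)[C@@H](CNC(=O)c2cc(Br)c[nH]2)[C@@H]1C(=O)Oc1ccc(cc1)[N+](=O)[O-]
F12 | step 13 | bis(beta-keto dimethylsulfoxonium ylide) derived from 16 | C[S+](C)(=O)[CH-]C(=O)[C@H]1[C@H](CNC(=O)c2ccc[nH]2)[C@@H](CNC(=O)c2cc(Br)c[nH]2)[C@@H]1C(=O)[CH-][S+](C)(C)=O
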